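**Retrosynthetic overview**
- Last bond: the ring A C–CH3 (next to OMe), by decarboxylative radical methylation of the only free quinone C–H.
- Ring A–chain bond: Knoevenagel/transfer-hydrogenation (reductive alkylation) of 2-hydroxy-5-methoxybenzoquinone with the chain aldehyde; this puts the chain next to OH.
- Ring B–chain bond (key step): Grignard 1,2-addition to O-protected 2-hydroxy-5-methoxy-3-methylbenzoquinone, then an alkoxide-driven 1,2-alkyl shift to the neighbouring C–H and aromatisation; this puts the chain next to OMe.
- Both quinone cores come from p-benzoquinone (dimethoxylation, mono-hydrolysis, reductive C-methylation for ring B); the C14 linker comes from 7-bromohept-1-ene, 1,6-dibromohexane and CO.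
- No ring is built: both six-membered rings are carried over from p-benzoquinone; ring B is completed first, ring A last.

Assumption: the target has no stereocentre and no stereogenic double bond, so it is one achiral compound and needs no stereocontrol; the linker is read as fourteen CH2 groups.

**Route**

Step 1
Reactants: 1 p-benzoquinone
Product: 3 2,5-dimethoxy-1,4-benzoquinone, via methoxybenzoquinone 2 (not isolated)
Conditions: MeOH, ZnCl2 (0.3 equiv), 65 °C; 3 equiv of 1, two of them act as oxidant
Reagents that add atoms: methanol (CO)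
Why: ZnCl2-catalysed oxa-Michael addition of methanol with reoxidation by excess quinone, run twice (oxidative alkoxylation of a quinone); the second methanol enters at C5, the position β to the carbonyl that is not deactivated as a vinylogous ester.

Step 2
Reactants: 3 2,5-dimethoxy-1,4-benzoquinone
Product: 5 2-hydroxy-5-methoxy-1,4-benzoquinone, via sodium quinolate 4 (not isolated)
Conditions: NaOH (1.05 equiv), H2O/THF, 0 → 23 °C; then 1 M HCl
Reagents that add atoms: sodium hydroxide ([Na+].[OH-])
Why: Vinylogous ester saponification by addition–elimination; the first hydrolysis gives a vinylogous carboxylate that hydroxide no longer attacks, so the reaction stops at the mono-ether of the symmetric substrate.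

Step 3
Reactants: 5 2-hydroxy-5-methoxy-1,4-benzoquinone
Product: 7 2-hydroxy-5-methoxy-3-methyl-1,4-benzoquinone, via methylidene trione 6 (not isolated)
Conditions: aq. CH2O (37%, 1.5 equiv), Hantzsch ester (1.2 equiv), L-proline (10 mol%), EtOH, 23 °C
Reagents that add atoms: formaldehyde (C=O)
Why: Proline-catalysed Knoevenagel condensation at the enolic carbon followed by Hantzsch-ester transfer hydrogenation (three-component reductive alkylation); only the carbon next to the hydroxyl is nucleophilic, which fixes the methyl next to OH.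

Step 4
Reactants: 8 7-bromohept-1-ene; 9 1,6-dibromohexane
Product: 11 13-bromotridec-1-ene, via heptenyl Grignard 10 (not isolated)
Conditions: 8, Mg, THF, 40 °C; then added to 9 (3 equiv), Li2CuCl4 (2 mol%), THF, −10 → 23 °C
Reagents that add atoms: none
Why: Copper-catalysed Grignard–alkyl bromide cross-coupling (Kochi coupling); the excess of dibromide holds it at mono-substitution and the surplus is distilled off.

Step 5
Reactants: 11 13-bromotridec-1-ene
Product: 13 14-bromo-1,1-dimethoxytetradecane, via bromo aldehyde 12 (not isolated)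
Conditions: Rh(acac)(CO)2 (0.5 mol%), BiPhePhos (1.5 mol%), CO/H2 (1:1, 10 bar), toluene, 70 °C; then HC(OMe)3 (3 equiv), pTsOH·H2O (2 mol%), 23 °C
Reagents that add atoms: carbon monoxide ([C-]#[O+]); trimethyl orthoformate (COC(OC)OC)
Why: Linear-selective rhodium/bisphosphite hydroformylation of the terminal alkene, then acid-catalysed acetalisation in the same pot; the primary bromide is inert to both.

Step 6
Reactants: 7 2-hydroxy-5-methoxy-3-methyl-1,4-benzoquinone; 13 14-bromo-1,1-dimethoxytetradecane
Product: 20 14-(5-hydroxy-2-methoxy-4-methyl-3,6-dioxocyclohexa-1,4-dien-1-yl)tetradecanal, via acetal Grignard 14 (not isolated), via sodium salt 15 (not isolated), via MOM ether 16 (not isolated), via quinol adduct 17 (not isolated), via MOM hydroquinone 18 (not isolated), via triol aldehyde 19 (not isolated)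
Conditions: 13, Mg, THF, 45 °C (gives 14); 7, NaH (1.0 equiv), THF, 0 °C, then MOMCl (1.0 equiv); LaCl3·2LiCl (1.0 equiv), 14 (1.3 equiv), −78 → 23 °C; then 3 M HCl, THF, 40 °C (N2); then air, EtOAc/H2O
Reagents that add atoms: water (O)
Why: Proposed new method: the quinolate is capped in the flask as its MOM ether so the ring stays a neutral acceptor, the lanthanum-activated Grignard adds 1,2 to the less hindered carbonyl (the one flanked by the C–H carbon), and on warming the tertiary alkoxide pushes the alkyl group in a 1,2-shift onto that neighbouring C–H carbon, which is the β-carbon of the metal-chelated α-methoxy enone (a vinylogous α-ketol or quinol–enedione rearrangement) and not onto the oxygen-bearing neighbour, enolisation to the hydroquinone making the shift irreversible; the shift is run under basic, non-ionising conditions because acid would instead expel the tertiary hydroxyl with loss of the methoxy group (Stork–Danheiser-type transposition), and only after aromatisation does aqueous HCl remove MOM and acetal before air oxidises the triol to the hydroxyquinone; the closest known reactions are organolithium 1,2-addition to alkoxyquinones and the acid- or base-promoted quinol–enedione (dienone–phenol type) rearrangement of p-quinols, which has not been shown as a one-flask C–H alkylation of a hydroxyquinone.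

Step 7
Reactants: 20 14-(5-hydroxy-2-methoxy-4-methyl-3,6-dioxocyclohexa-1,4-dien-1-yl)tetradecanal; 5 2-hydroxy-5-methoxy-1,4-benzoquinone
Product: 22 2-hydroxy-3-[14-(5-hydroxy-2-methoxy-4-methyl-3,6-dioxocyclohexa-1,4-dien-1-yl)tetradecyl]-5-methoxy-1,4-benzoquinone, via alkylidene trione 21 (not isolated)
Conditions: 5 (1.2 equiv), Hantzsch ester (1.5 equiv), L-proline (20 mol%), CH2Cl2, 23 °C; air on work-up
Reagents that add atoms: none
Why: The same organocatalytic Knoevenagel/transfer-hydrogenation (three-component reductive alkylation); 5 reacts only at the carbon next to its OH and the fully substituted ring B of 20 has no nucleophilic C–H, so the chain ends next to OH in ring A.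

Step 8
Reactants: 22 2-hydroxy-3-[14-(5-hydroxy-2-methoxy-4-methyl-3,6-dioxocyclohexa-1,4-dien-1-yl)tetradecyl]-5-methoxy-1,4-benzoquinone
Product: 23 2-hydroxy-3-[14-(5-hydroxy-2-methoxy-4-methyl-3,6-dioxocyclohexa-1,4-dien-1-yl)tetradecyl]-5-methoxy-6-methyl-1,4-benzoquinone (target)
Conditions: AcOH (10 equiv), AgNO3 (0.2 equiv), (NH4)2S2O8 (2.5 equiv), MeCN/H2O (2:1), 65 °C
Reagents that add atoms: acetic acid (CC(=O)O)
Why: Silver-catalysed decarboxylative radical alkylation of a quinone (Jacobsen–Torssell, Minisci type): the methyl radical adds to the only remaining quinone C–H, on ring A next to OMe, and persulfate reoxidises the adduct.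

**Compound list**

1 | p-benzoquinone | O=C1C=CC(=O)C=C1 | starting material
2 | 2-methoxy-1,4-benzoquinone | COC1=CC(=O)C=CC1=O | intermediate (not isolated)
3 | 2,5-dimethoxy-1,4-benzoquinone | COC1=CC(=O)C(OC)=CC1=O | intermediate
4 | sodium 4-methoxy-3,6-dioxocyclohexa-1,4-dien-1-olate | [Na+].[O-]C1=CC(=O)C(OC)=CC1=O | intermediate (not isolated)
5 | 2-hydroxy-5-methoxy-1,4-benzoquinone | OC1=CC(=O)C(OC)=CC1=O | intermediate
6 | 5-methoxy-3-methylidenecyclohex-5-ene-1,2,4-trione | C=C1C(=O)C(=O)C=C(OC)C1=O | intermediate (not isolated)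
7 | 2-hydroxy-5-methoxy-3-methyl-1,4-benzoquinone | OC1=C(C)C(=O)C(OC)=CC1=O | intermediate
8 | 7-bromohept-1-ene | C=CCCCCCBr | starting material
9 | 1,6-dibromohexane | BrCCCCCCBr | starting material
10 | hept-6-en-1-ylmagnesium bromide | C=CCCCCC[Mg]Br | intermediate (not isolated)
11 | 13-bromotridec-1-ene | C=CCCCCCCCCCCCBr | intermediate
12 | 14-bromotetradecanal | O=CCCCCCCCCCCCCCBr | intermediate (not isolated)
13 | 14-bromo-1,1-dimethoxytetradecane | COC(OC)CCCCCCCCCCCCCBr | intermediate
14 | (14,14-dimethoxytetradecyl)magnesium bromide | COC(OC)CCCCCCCCCCCCC[Mg]Br | intermediate (not isolated)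
15 | sodium 4-methoxy-2-methyl-3,6-dioxocyclohexa-1,4-dien-1-olate | [Na+].[O-]C1=C(C)C(=O)C(OC)=CC1=O | intermediate (not isolated)
16 | 5-methoxy-2-(methoxymethoxy)-3-methyl-1,4-benzoquinone | COCOC1=C(C)C(=O)C(OC)=CC1=O | intermediate (not isolated)
17 | 4-(14,14-dimethoxytetradecyl)-4-hydroxy-6-methoxy-3-(methoxymethoxy)-2-methylcyclohexa-2,5-dien-1-one (present as its bromomagnesium alkoxide) | OC1(CCCCCCCCCCCCCC(OC)OC)C=C(OC)C(=O)C(C)=C1OCOC | intermediate (not isolated)
18 | 3-(14,14-dimethoxytetradecyl)-2-methoxy-5-(methoxymethoxy)-6-methylbenzene-1,4-diol (present as its bromomagnesium phenoxide) | COC(OC)CCCCCCCCCCCCCc1c(O)c(OCOC)c(C)c(O)c1OC | intermediate (not isolated)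
19 | 14-(2,3,5-trihydroxy-6-methoxy-4-methylphenyl)tetradecanal | O=CCCCCCCCCCCCCCc1c(O)c(O)c(C)c(O)c1OC | intermediate (not isolated)
20 | 14-(5-hydroxy-2-methoxy-4-methyl-3,6-dioxocyclohexa-1,4-dien-1-yl)tetradecanal | O=CCCCCCCCCCCCCCC1=C(OC)C(=O)C(C)=C(O)C1=O | intermediate
21 | 3-[14-(5-hydroxy-2-methoxy-4-methyl-3,6-dioxocyclohexa-1,4-dien-1-yl)tetradecylidene]-5-methoxycyclohex-5-ene-1,2,4-trione (alkene geometry not defined) | COC1=CC(=O)C(=O)C(=CCCCCCCCCCCCCCC2=C(OC)C(=O)C(C)=C(O)C2=O)C1=O | intermediate (not isolated)
22 | 2-hydroxy-3-[14-(5-hydroxy-2-methoxy-4-methyl-3,6-dioxocyclohexa-1,4-dien-1-yl)tetradecyl]-5-methoxy-1,4-benzoquinone | COC1=CC(=O)C(O)=C(CCCCCCCCCCCCCCC2=C(OC)C(=O)C(C)=C(O)C2=O)C1=O | intermediate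
23 | 2-hydroxy-3-[14-(5-hydroxy-2-methoxy-4-methyl-3,6-dioxocyclohexa-1,4-dien-1-yl)tetradecyl]-5-methoxy-6-methyl-1,4-benzoquinone | COC1=C(C)C(=O)C(O)=C(CCCCCCCCCCCCCCC2=C(OC)C(=O)C(C)=C(O)C2=O)C1=O | target

**Step count and risks**

Total: 8 steps. Longest linear sequence: 6 steps (1 → 3 → 5 → 7 → 20 → 22 → 23).

The three steps most likely to fail:

Step 6 (the proposed new step). The Grignard may reduce the quinone by electron transfer, add to the other carbonyl, or the alkoxide may not undergo the shift, in which case acid work-up gives the methoxy-loss product. The fallback uses known chemistry, sets out from 7 and 13 and comes back at 20. Compound 7 is reduced with Na2S2O4 (EtOAc/H2O) to 5-methoxy-3-methylbenzene-1,2,4-triol F1. This is capped at once (NaH, MOMCl, DMF) as 1-methoxy-2,4,5-tris(methoxymethoxy)-3-methylbenzene F2. Its single aryl C–H, flanked by OMe and OMOM, is lithiated (n-BuLi, TMEDA, THF, −20 °C) and alkylated with 13 (CuBr·SMe2 cat.) to give 1-(14,14-dimethoxytetradecyl)-2-methoxy-3,5,6-tris(methoxymethoxy)-4-methylbenzene F3. 3 M HCl in THF then removes the three MOM groups and the acetal to give 19, which air oxidises to 20. This is directed ortho-metalation and alkylation of a polyalkoxyarene followed by hydroquinone autoxidation.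

Step 8. Persulfate can degrade the two hydroxyquinone rings and conversion may stall, leaving 22 that is hard to separate from 23. The fallback sets out from 22 and comes back at 23. Electrophilic bromination of the only quinone C–H (NBS, MeCN, 0 °C) gives 2-bromo-6-hydroxy-5-[14-(5-hydroxy-2-methoxy-4-methyl-3,6-dioxocyclohexa-1,4-dien-1-yl)tetradecyl]-3-methoxy-1,4-benzoquinone F4. Suzuki–Miyaura methylation (trimethylboroxine, Pd(dppf)Cl2, K2CO3, dioxane/H2O, 80 °C) then gives 23.

Step 3. With formaldehyde the methylidene trione 6 can be trapped by a second molecule of 5 to give a methylene-bridged dimer before hydride transfer. The fallback sets out from 5 and comes back at 7. A Mannich reaction (aq. Me2NH, aq. CH2O, EtOH, 23 °C) gives the isolable 3-[(dimethylamino)methyl]-2-hydroxy-5-methoxy-1,4-benzoquinone F5. Hydrogenolysis of the benzylic-type C–N bond (H2, Pd/C, AcOH), with air reoxidation on work-up, gives 7.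

**Further compounds**

F1 | step 6 | 5-methoxy-3-methylbenzene-1,2,4-triol | COc1cc(O)c(O)c(C)c1O
F2 | step 6 | 1-methoxy-2,4,5-tris(methoxymethoxy)-3-methylbenzene | COc1cc(OCOC)c(OCOC)c(C)c1OCOC
F3 | step 6 | 1-(14,14-dimethoxytetradecyl)-2-methoxy-3,5,6-tris(methoxymethoxy)-4-methylbenzene | COC(OC)CCCCCCCCCCCCCc1c(OC)c(OCOC)c(C)c(OCOC)c1OCOC
F4 | step 8 | 2-bromo-6-hydroxy-5-[14-(5-hydroxy-2-methoxy-4-methyl-3,6-dioxocyclohexa-1,4-dien-1-yl)tetradecyl]-3-methoxy-1,4-benzoquinone | COC1=C(Br)C(=O)C(O)=C(CCCCCCCCCCCCCCC2=C(OC)C(=O)C(C)=C(O)C2=O)C1=O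
F5 | step 3 | 3-[(dimethylamino)methyl]-2-hydroxy-5-methoxy-1,4-benzoquinone | CN(C)CC1=C(O)C(=O)C=C(OC)C1=O
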